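**Retrosynthetic overview**
- The butenolide is attached last: the E-dienyl lactone is cut at C12–C13 into a bicyclic C9-vinyl ent-labdane core and 3-bromofuran-2(5H)-one (Heck).
- Both rings are cut in one operation: an epoxide-initiated cation–olefin bicyclization of an acyclic (2S,3R)-epoxy acetate, ring A first (C4–C5 bond), then ring B (C10–C9 bond), terminated by a 2-(silylmethyl)-1,3-diene so that the 8(17)-methylidene and the C9 vinyl group emerge directly.
- The epoxide comes from a (2Z)-allylic alcohol by Katsuki–Sharpless epoxidation; the Z-CH2O group becomes the axial C19.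
- The acyclic chain comes from pent-4-yn-1-ol: isopropenyl addition, Johnson–Claisen (E-alkene), syn-carbocupration/vinylation (dienylsilane), then β-oxido ylide hydroxymethylation (Z-allylic alcohol).

Assumption: the target is 19-O-acetyl-14-deoxy-11,12-didehydroandrographolide (ent-labdane); labdane locants C1–C20 are used for atoms of the acyclic precursors, and all numbered starting materials are taken as catalogue items.

**Route**

Step 1
Reactants: 1 pent-4-yn-1-ol
Product: 2 pent-4-ynal
Conditions: PhI(OAc)2 (1.1 equiv), TEMPO (10 mol %), CH2Cl2, rt; distil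
Reagents that add atoms: none
Why: TEMPO/oxoammonium oxidation of a primary alcohol stops at the aldehyde and leaves the terminal alkyne untouched.

Step 2
Reactants: 2 pent-4-ynal; 3 isopropenylmagnesium bromide
Product: 4 rac-2-methylhept-1-en-6-yn-3-ol
Conditions: THF, −78 → 0 °C; then H2O/NH4Cl
Reagents that add atoms: none
Why: Grignard 1,2-addition to the aldehyde is much faster than deprotonation of the alkyne C–H at low temperature; the new carbinol centre is racemic and is erased in step 3.

Step 3
Reactants: 4 rac-2-methylhept-1-en-6-yn-3-ol; 5 triethyl orthoacetate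
Product: 7 ethyl (4E)-4-methylnon-4-en-8-ynoate, via ketene acetal 6 (not isolated)
Conditions: 5 (5 equiv), EtCO2H (cat.), 140 °C, EtOH distilled off
Reagents that add atoms: none
Why: Johnson–Claisen rearrangement; the chair [3,3] shift of the ketene acetal with the homopropargyl group pseudo-equatorial gives the 4E trisubstituted alkene (the future C10=C5) with >95:5 selectivity.

Step 4
Reactants: 7 ethyl (4E)-4-methylnon-4-en-8-ynoate; 8 (trimethylsilyl)methylmagnesium chloride; 9 vinyl bromide
Product: 12 ethyl (4E,8Z)-4-methyl-8-[(trimethylsilyl)methyl]undeca-4,8,10-trienoate, via alkenylcopper 10 (not isolated), via alkenylzinc bromide 11 (not isolated)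
Conditions: 8, CuBr·SMe2, Et2O/Me2S, −45 °C; 7, −45 → −20 °C; ZnBr2, 9, Pd(PPh3)4 (5 mol %), THF, −20 °C → rt
Reagents that add atoms: none
Why: Normant syn-carbocupration puts CH2SiMe3 on the internal and copper on the terminal alkyne carbon, and stereoretentive copper-to-zinc exchange followed by Negishi-type Pd-catalysed alkenyl–alkenyl coupling places the vinyl group cis to CH2SiMe3 (8Z), the geometry that later makes the C9 vinyl group equatorial; the organocopper does not attack the ester at −20 °C.

Step 5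
Reactants: 12 ethyl (4E,8Z)-4-methyl-8-[(trimethylsilyl)methyl]undeca-4,8,10-trienoate
Product: 13 (4E,8Z)-4-methyl-8-[(trimethylsilyl)methyl]undeca-4,8,10-trienal
Conditions: i-Bu2AlH (1.05 equiv), CH2Cl2, −78 °C; then MeOH, aq. potassium sodium tartrate
Reagents that add atoms: none
Why: DIBAL-H half-reduction of an ester at −78 °C in a non-coordinating solvent stops at the aldehyde oxidation level, and the allylsilane and alkenes are inert to the hydride.

Step 6
Reactants: 13 (4E,8Z)-4-methyl-8-[(trimethylsilyl)methyl]undeca-4,8,10-trienal; 14 ethyltriphenylphosphonium bromide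
Product: 17 (2Z,6E,10Z)-2,6-dimethyl-10-[(trimethylsilyl)methyl]trideca-2,6,10,12-tetraen-1-ol, via betaine 15 (not isolated), via β-oxido ylide 16 (not isolated)
Conditions: 14, n-BuLi (1.0 equiv), THF, 0 °C; 13, −78 °C; n-BuLi (1.05 equiv), −78 → −20 °C; (CH2O)n (dry, excess), 0 °C → rt
Reagents that add atoms: formaldehyde (from paraformaldehyde), C=O
Why: Corey–Yamamoto/Schlosser β-oxido ylide hydroxymethylation (Wittig variant); the oxygen of the original aldehyde leaves as Ph3P=O, so the new CH2OH ends up cis to the chain (2Z), the geometry that SeO2 oxidation cannot give.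

Step 7
Reactants: 17 (2Z,6E,10Z)-2,6-dimethyl-10-[(trimethylsilyl)methyl]trideca-2,6,10,12-tetraen-1-ol
Product: 19 [(2S,3R)-2-methyl-3-{(3E,7Z)-3-methyl-7-[(trimethylsilyl)methyl]deca-3,7,9-trien-1-yl}oxiran-2-yl]methyl acetate, via epoxy alcohol 18 (not isolated)
Conditions: Ti(Oi-Pr)4 (10 mol %), L-(+)-diethyl tartrate (12 mol %), t-BuOOH (1.5 equiv), 4 Å MS, CH2Cl2, −20 °C; then Et3N, Ac2O (2 equiv), DMAP (cat.), −20 → 0 °C
Reagents that add atoms: tert-butyl hydroperoxide, CC(C)(C)OO; acetic anhydride, CC(=O)OC(C)=O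
Why: Katsuki–Sharpless asymmetric epoxidation is hydroxyl-directed, so only the C3=C4 alkene reacts, and L-(+)-tartrate delivers oxygen to the same face as in geraniol → (2S,3S)-epoxygeraniol, here giving the (2S,3R)-epoxide (about 90% ee expected for a Z-trisubstituted allylic alcohol), which fixes C3 directly and C4 after inversion; acetylation in the same flask follows the known in situ derivatization of these epoxidations.

Step 8
Reactants: 19 [(2S,3R)-2-methyl-3-{(3E,7Z)-3-methyl-7-[(trimethylsilyl)methyl]deca-3,7,9-trien-1-yl}oxiran-2-yl]methyl acetate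
Product: 20 [(1R,2R,4aR,5R,8aS)-5-ethenyl-2-hydroxy-1,4a-dimethyl-6-methylidenedecahydronaphthalen-1-yl]methyl acetate
Conditions: MeAlCl2 (2.5 equiv), CH2Cl2 (0.01 M), −78 °C; then Et3N/MeOH, aq. potassium sodium tartrate
Reagents that add atoms: none
Why: Proposed new method: MeAlCl2 activates the epoxide, the E-C5=C10 alkene attacks C4 anti to the C–O bond (inversion, so the Z-derived CH2OAc becomes axial and the C3 oxygen equatorial), and C9 of the 2-(silylmethyl)-1,3-diene closes ring B through a chair–chair anti-addition array that sets C5, C10 and C9 (vinyl equatorial) from the epoxide configuration, the positive charge arriving at C8 β to silicon so that loss of Me3Si gives only the 8(17)-methylidene, while the six-membered ring size forces reaction through the γ-carbon (C9) of the pentadienylsilane and leaves the C11=C12 vinyl group intact; the closest known reaction types are Lewis-acid epoxy-polyene bicyclizations terminated by simple allylsilanes and Hosomi–Sakurai reactions of pentadienylsilanes.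

Step 9
Reactants: 20 [(1R,2R,4aR,5R,8aS)-5-ethenyl-2-hydroxy-1,4a-dimethyl-6-methylidenedecahydronaphthalen-1-yl]methyl acetate; 21 3-bromofuran-2(5H)-one
Product: 22 {(1R,2R,4aR,5R,8aS)-2-hydroxy-1,4a-dimethyl-6-methylidene-5-[(E)-2-(2-oxo-2,5-dihydrofuran-3-yl)ethenyl]decahydronaphthalen-1-yl}methyl acetate (19-O-acetyl-14-deoxy-11,12-didehydroandrographolide)
Conditions: Pd(OAc)2 (10 mol %), n-Bu4NCl (1 equiv), NaHCO3 (2.5 equiv), DMF, 60 °C
Reagents that add atoms: none
Why: Mizoroki–Heck reaction under Jeffery conditions; zerovalent palladium inserts into the α-bromobutenolide C–Br bond, adds to the terminal carbon of the monosubstituted vinyl group (the 1,1-disubstituted methylidene is much slower) and syn β-hydride elimination toward C12–H gives the conjugated E-diene without touching any stereocentre, the free alcohol or the acetate.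

**Compound list**
1 | pent-4-yn-1-ol | C#CCCCO | starting material
2 | pent-4-ynal | C#CCCC=O | intermediate
3 | isopropenylmagnesium bromide | CC(=C)[Mg]Br | starting material
4 | rac-2-methylhept-1-en-6-yn-3-ol | C=C(C)C(O)CCC#C | intermediate
5 | triethyl orthoacetate | CC(OCC)(OCC)OCC | starting material
6 | ketene acetal, 3-[(1-ethoxyethenyl)oxy]-2-methylhept-1-en-6-yne | C=C(C)C(CCC#C)OC(=C)OCC | intermediate
7 | ethyl (4E)-4-methylnon-4-en-8-ynoate | CCOC(=O)CC/C(C)=C/CCC#C | intermediate
8 | (trimethylsilyl)methylmagnesium chloride | C[Si](C)(C)C[Mg]Cl | starting material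
9 | vinyl bromide | C=CBr | starting material
10 | alkenylcopper, ethyl (4E,8Z)-9-cuprio-4-methyl-8-[(trimethylsilyl)methyl]nona-4,8-dienoate | CCOC(=O)CC/C(C)=C/CC/C(C[Si](C)(C)C)=C/[Cu] | intermediate
11 | alkenylzinc bromide, ethyl (4E,8Z)-9-(bromozincio)-4-methyl-8-[(trimethylsilyl)methyl]nona-4,8-dienoate | CCOC(=O)CC/C(C)=C/CC/C(C[Si](C)(C)C)=C/[Zn]Br | intermediate
12 | ethyl (4E,8Z)-4-methyl-8-[(trimethylsilyl)methyl]undeca-4,8,10-trienoate | CCOC(=O)CC/C(C)=C/CC/C(C[Si](C)(C)C)=C/C=C | intermediate
13 | (4E,8Z)-4-methyl-8-[(trimethylsilyl)methyl]undeca-4,8,10-trienal | O=CCC/C(C)=C/CC/C(C[Si](C)(C)C)=C/C=C | intermediate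
14 | ethyltriphenylphosphonium bromide | CC[P+](c1ccccc1)(c1ccccc1)c1ccccc1.[Br-] | starting material
15 | betaine, (6E,10Z)-6-methyl-10-[(trimethylsilyl)methyl]-2-(triphenylphosphaniumyl)trideca-6,10,12-trien-3-olate (diastereomer mixture) | CC([P+](c1ccccc1)(c1ccccc1)c1ccccc1)C([O-])CC/C(C)=C/CC/C(C[Si](C)(C)C)=C/C=C | intermediate
16 | β-oxido ylide, lithium (6E,10Z)-6-methyl-10-[(trimethylsilyl)methyl]-2-(triphenyl-λ5-phosphanylidene)trideca-6,10,12-trien-3-olate | [Li+].CC(=P(c1ccccc1)(c1ccccc1)c1ccccc1)C([O-])CC/C(C)=C/CC/C(C[Si](C)(C)C)=C/C=C | intermediate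
17 | (2Z,6E,10Z)-2,6-dimethyl-10-[(trimethylsilyl)methyl]trideca-2,6,10,12-tetraen-1-ol | OC/C(C)=C\CC/C(C)=C/CC/C(C[Si](C)(C)C)=C/C=C | intermediate
18 | epoxy alcohol, [(2S,3R)-2-methyl-3-{(3E,7Z)-3-methyl-7-[(trimethylsilyl)methyl]deca-3,7,9-trien-1-yl}oxiran-2-yl]methanol | OC[C@]1(C)O[C@@H]1CC/C(C)=C/CC/C(C[Si](C)(C)C)=C/C=C | intermediate
19 | [(2S,3R)-2-methyl-3-{(3E,7Z)-3-methyl-7-[(trimethylsilyl)methyl]deca-3,7,9-trien-1-yl}oxiran-2-yl]methyl acetate | CC(=O)OC[C@]1(C)O[C@@H]1CC/C(C)=C/CC/C(C[Si](C)(C)C)=C/C=C | intermediate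
20 | [(1R,2R,4aR,5R,8aS)-5-ethenyl-2-hydroxy-1,4a-dimethyl-6-methylidenedecahydronaphthalen-1-yl]methyl acetate | C=C1CC[C@@H]2[C@](C)(COC(C)=O)[C@H](O)CC[C@@]2(C)[C@@H]1C=C | intermediate
21 | 3-bromofuran-2(5H)-one | O=C1OCC=C1Br | starting material
22 | {(1R,2R,4aR,5R,8aS)-2-hydroxy-1,4a-dimethyl-6-methylidene-5-[(E)-2-(2-oxo-2,5-dihydrofuran-3-yl)ethenyl]decahydronaphthalen-1-yl}methyl acetate | C=C1CC[C@@H]2[C@](C)(COC(C)=O)[C@H](O)CC[C@@]2(C)[C@@H]1/C=C/C1=CCOC1=O | target

**Totals and risks**
Total step count: 9. Longest linear sequence: 9 steps (1 → 22); all coupling partners are purchased.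

The three steps most likely to fail:

Step 8, the bicyclization. The acetate carbonyl may open the activated epoxide before the alkene does, the dienylsilane may lose silicon early, or ring B may not close. The fallback puts the ester on after the rings are made instead of carrying it through the cationic step. It sets out from 18, isolated by ordinary work-up of the epoxidation without adding the anhydride. Silylation (TBSCl, imidazole, DMF) gives the epoxy silyl ether F1, whose oxygen substituent cannot participate. The same MeAlCl2 cyclization gives the bicyclic silyl ether F2. TBAF in THF frees the bicyclic 3,19-diol F3. Acetylation of the primary C19 hydroxyl only (Ac2O 1.05 equiv, 2,4,6-collidine, CH2Cl2, −40 °C, or vinyl acetate with Candida antarctica lipase B) comes back to the route at 20.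

Step 9, the Heck coupling. β-Hydride elimination toward the doubly allylic C9–H or alkene migration could erode the yield. The fallback sets out from 20. Cross-metathesis with pinacol vinylboronate (second-generation Grubbs catalyst, (H2IMes)(PCy3)Cl2Ru=CHPh, CH2Cl2, 40 °C) gives the E-alkenyl pinacolboronate F4. Stereoretentive Suzuki–Miyaura coupling with 21 (PdCl2(dppf), K3PO4, THF/H2O, 50 °C) comes back at 22.

Step 4, the carbocupration/vinylation. Silylmethylcopper reagents add sluggishly to alkynes, and copper acetylide formation can compete. The fallback sets out from 7. syn-Bromoboration (BBr3, CH2Cl2, −78 °C, then pinacol) gives the Z-bromoalkenyl pinacolboronate F5. Negishi coupling at the C–Br bond with Me3SiCH2ZnCl (from 8 and ZnCl2; Pd(t-Bu3P)2, THF) gives the silylmethyl alkenyl pinacolboronate F6. Suzuki–Miyaura coupling with 9 (PdCl2(dppf), K3PO4, THF/H2O) comes back at 12 with the same 8Z geometry.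

**Further compounds**
F1 | step 8 | epoxy silyl ether, tert-butyl{[(2S,3R)-2-methyl-3-{(3E,7Z)-3-methyl-7-[(trimethylsilyl)methyl]deca-3,7,9-trien-1-yl}oxiran-2-yl]methoxy}dimethylsilane | CC(C)(C)[Si](C)(C)OC[C@]1(C)O[C@@H]1CC/C(C)=C/CC/C(C[Si](C)(C)C)=C/C=C
F2 | step 8 | bicyclic silyl ether, (1R,2R,4aR,5R,8aS)-1-({[tert-butyl(dimethyl)silyl]oxy}methyl)-5-ethenyl-1,4a-dimethyl-6-methylidenedecahydronaphthalen-2-ol | C=C1CC[C@@H]2[C@](C)(CO[Si](C)(C)C(C)(C)C)[C@H](O)CC[C@@]2(C)[C@@H]1C=C
F3 | step 8 | bicyclic 3,19-diol, (1R,2R,4aR,5R,8aS)-5-ethenyl-1-(hydroxymethyl)-1,4a-dimethyl-6-methylidenedecahydronaphthalen-2-ol | C=C1CC[C@@H]2[C@](C)(CO)[C@H](O)CC[C@@]2(C)[C@@H]1C=C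
F4 | step 9 | E-alkenyl pinacolboronate, {(1R,2R,4aR,5R,8aS)-2-hydroxy-1,4a-dimethyl-6-methylidene-5-[(E)-2-(4,4,5,5-tetramethyl-1,3,2-dioxaborolan-2-yl)ethenyl]decahydronaphthalen-1-yl}methyl acetate | C=C1CC[C@@H]2[C@](C)(COC(C)=O)[C@H](O)CC[C@@]2(C)[C@@H]1/C=C/B1OC(C)(C)C(C)(C)O1
F5 | step 4 | Z-bromoalkenyl pinacolboronate, ethyl (4E,8Z)-8-bromo-4-methyl-9-(4,4,5,5-tetramethyl-1,3,2-dioxaborolan-2-yl)nona-4,8-dienoate | CCOC(=O)CC/C(C)=C/CC/C(Br)=C/B1OC(C)(C)C(C)(C)O1
F6 | step 4 | silylmethyl alkenyl pinacolboronate, ethyl (4E,8Z)-4-methyl-9-(4,4,5,5-tetramethyl-1,3,2-dioxaborolan-2-yl)-8-[(trimethylsilyl)methyl]nona-4,8-dienoate | CCOC(=O)CC/C(C)=C/CC/C(C[Si](C)(C)C)=C/B1OC(C)(C)C(C)(C)O1
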